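## Structural features

The target is a (2S)-flavanone: benzene ring A is fused through C4a and C8a to the dihydropyranone ring C (O1, C2, C3, C4), and the catechol ring B sits on C2. Ring A is fully differentiated: a hydroxyl at C5 hydrogen-bonded to the C4 carbonyl, hydrogen at C6, a methoxy group at C7 and, at C8, a (2Z)-4-hydroxy-3-methylbut-2-enyl chain with a trisubstituted alkene and a primary allylic alcohol. C2 is the only stereocentre, so no stereocentres are adjacent; the second stereochemical element is the Z double bond C2''=C3''. C2 is benzylic, bonded to O1 and β to the ketone, so its configuration is lost when base opens ring C to the 2'-hydroxychalcone or when acid ionises the C2–O1 bond. The catechol is sensitive to oxidation and base, the allylic alcohol and the alkene to strong protic or Lewis acids, and the alkene rules out hydrogenation or hydrogenolysis. The real difficulties are to set and keep C2 as one enantiomer, to tell the oxygens at C5 and C7 apart, to place the chain at C8 and not C6, and to secure the Z geometry. The key step uses the pattern of ring A: of the two carbons ortho to O1, C8 already carries the side chain, so an acyl cation tethered to O1 through C2 and C3 can reach only C4a, which is activated by O1 and the C5 oxygen (ortho) and by the C7 oxygen (para).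

## Logic of the disconnections

22 to 21: the two aryl O–acetyl bonds and the O–Si bond are cut. The catechol and the allylic alcohol must be masked during the Lewis-acid steps, and the acetates also make ring B electron-poor. The forward step must avoid base (ring C) and strong acid (allylic alcohol), which points to dilute acidic methanolysis.

21 to 20: the O5–CH3 bond is cut. This returns ring A to two identical methoxy groups and hence to a symmetric phenol. The forward step must cleave only the methoxy group peri to the C4 carbonyl, which chelation to magnesium should allow.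

20 to 18 (through 19): the C4–C4a bond is cut. Ring C and the ketone disappear, and what remains is an acyclic acid whose stereocentre is an ether carbon. The forward acylation must be faster than heterolysis of the benzylic C2–O1 bond, and it relies on C8 being blocked.

18 to 17: the carboxyl O–allyl bond is cut. The acid must be masked during ether formation. An allyl ester is chosen because zerovalent palladium frees the acid under neutral conditions, whereas hydroxide would expel the β-aryloxy group (E1cB) and cleave the acetates.

17 to 10 and 16: the O1–C2 bond is cut. This is the convergent cut into a ring A phenol and a ring B hydroxy ester of similar size, and it turns the stereocentre into a secondary carbinol. The forward substitution must proceed with clean inversion, so the carbinol must be R and ring B must not stabilise a benzylic cation.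

16 back to 11 (through 15, 14, 13 and 12): the carbinol C–H bond is cut (ketone reduction), then the bond between the aroyl carbon and the α-carbon (acylation of Meldrum's acid, alcoholysis with allyl alcohol), then the two O–acetyl bonds. The reduction must be enantioselective and spare the allyl ester and the acetates, so transfer hydrogenation is preferred to hydrogenation under H2 pressure.

10 to 8 and 7: the C8–C1'' bond is cut. The two ortho carbons of 8 are equivalent, and the chain arrives complete with its Z geometry. The forward step needs C- over O-alkylation, ortho over para attack, and substitution at the primary carbon without allylic shift.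

7 back to 1 (through 6, 5, 4, 3 and 2): C–Br goes back to C–OH, CH2OH to the methyl ester, and the C3''–CH3 bond is cut as a syn carbocupration of an ynoate, which fixes the Z geometry. The C–CO2Me bond is an acetylide acylation and the O–Si bond a silylation. The cuprate adduct must be protonated cold, before it can isomerise.

## Other disconnections considered

Alternative 1: The cut is the C2''=C3'' double bond, with O1 tied temporarily to C4'' as an ester.
- Forward: 8 would be O-allylated, rearranged (aromatic Claisen) and acylated to the methacrylate A2. The second-generation Grubbs catalyst would close the seven-membered lactone A1. Reduction would open it to the phenol–allylic alcohol A3, and selective silylation of the primary hydroxyl would join the chosen route at 10.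
- In favour: the ring enforces the Z geometry, since a seven-membered lactone cannot hold an E alkene. The C8–C1'' bond comes from a sigmatropic shift that can only reach an ortho carbon.
- Against: metathesis between a monosubstituted alkene and an electron-poor 1,1-disubstituted alkene to a trisubstituted conjugated alkene is slow. Ruthenium hydrides could shift the allyl double bond into conjugation, after which closure would give a six-membered lactone with one carbon fewer. The last step must distinguish a primary alcohol from a phenol.
- Comparison: on structure it is better than step 6 in regiocontrol and equal to the cuprate addition in geometry control, but it solves only the ring A fragment and says nothing about ring C or C2. On mechanism the ring closure is less certain than the stereospecific syn addition. On step economy it is equal: six operations from 8 to 10 against six for steps 1 to 6.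

Alternative 2: The cuts are C4a–C5 and C8–C8a; ring A is built onto a finished, enantiopure ring C.
- Forward: the electron-rich diene A5 would add to the brominated enol-ether double bond of the pyranone A4. Its chain-bearing terminus bonds to the oxygen-bearing carbon (the future C8a) and its ketene acetal carbon to the bromine-bearing carbon (the future C4a). Loss of HBr and methanol would aromatise ring A to A6.
- In favour: the constitution of the diene fixes 5-OH, 7-OMe and the C8 chain, so neither the phenol alkylation nor a late demethylation is needed. On this point it is better than the chosen plan. The stereocentre would come from a catalytic asymmetric hetero-Diels–Alder reaction, the equal of the transfer hydrogenation.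
- Against: the double bond of A4 is a vinylogous ester and a poor partner for an electron-rich diene. The new bond at the future C8a is crowded by the chain at C8. A5 needs a long preparation with control of its C3=C4 geometry and is hydrolytically labile. Aromatisation by base or heat can open ring C by β-elimination and erode C2. Removing methoxymethyl ethers needs stronger acid than acetates, which threatens the allylic alcohol.
- Comparison: the structural logic and the end game are better; the mechanism of the key reaction has much weaker support on this class of acceptor than the Friedel–Crafts closure; the step count would be similar.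

Alternative 3: The cut is the C2–C3 bond.
- Forward: Rh2(PTTL)4 would turn the diazoketone A7 into a carbene at C3 that inserts into a benzylic C–H bond of the O1-benzyl ether. This closes ring C and sets C2 in one step, giving A8.
- In favour: ring and stereocentre arise in one catalytic step, which is better in concept than reduction, substitution and acylation. The C–H bond is activated by oxygen and the aryl group. Neutral conditions allow an electron-rich ring B. One fluoride or acid treatment would remove all four silyl groups, one step fewer than the chosen end game.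
- Against: a carbene without a second acceptor is unselective. The ether oxygen O1 can attack it to give a five-membered oxonium ylide that rearranges by 1,2-shift of the benzyl group. Addition to ring B is possible, and six-membered insertion with high enantioselectivity is not assured. A7 needs a 2,6-dioxygenated benzoic acid with O5 and O7 already differentiated and the chain at C8, which is longer to make than 10, and its formation uses diazomethane chemistry on a hindered acid.
- Comparison: on structure it is the most direct of the four. On mechanism it carries the largest chemoselectivity and enantioselectivity risk, whereas the chosen plan separates a well-understood reduction from a well-understood ring closure. On step economy it is potentially shorter after the ring A acid, but not overall.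

Key step: step 13

Remark: the (R,R)-configured transfer-hydrogenation catalyst is assumed to follow the facial sense known for aryl alkyl ketones and so to give the R carbinol 16; if the sense were opposite, the (S,S)-catalyst would be used.

## Route

Step 1
Reactants: 1 prop-2-yn-1-ol (propargyl alcohol)
Product: 2 tert-butyldimethyl(prop-2-yn-1-yloxy)silane
Conditions: TBSCl, imidazole, CH2Cl2, 0 °C → rt
Reagents that add atoms: tert-butyldimethylsilyl chloride, C[Si](C)(Cl)C(C)(C)C
Why: Silyl ether formation at a primary alcohol; the terminal alkyne is not affected.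

Step 2
Reactants: 2 tert-butyldimethyl(prop-2-yn-1-yloxy)silane
Product: 4 methyl 4-(tert-butyldimethylsilyloxy)but-2-ynoate, via lithium acetylide 3 (not isolated)
Conditions: n-BuLi, THF, −78 °C; then ClCO2Me, −78 → 0 °C
Reagents that add atoms: methyl chloroformate, COC(=O)Cl
Why: Deprotonation of the terminal alkyne and C-acylation of the lithium acetylide with a chloroformate (acetylide carboxylation) should give the ynoate; the silyl ether is inert to both reagents.

Step 3
Reactants: 4 methyl 4-(tert-butyldimethylsilyloxy)but-2-ynoate
Product: 5 methyl (2Z)-4-(tert-butyldimethylsilyloxy)-3-methylbut-2-enoate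
Conditions: Me2CuLi (from MeLi and CuI), THF, −78 °C; MeOH then aq. NH4Cl at −78 °C
Reagents that add atoms: lithium dimethylcuprate, [Li+].C[Cu-]C
Why: Conjugate addition of an organocuprate to an ynoate is a syn carbocupration; protonation at −78 °C, before the alkenylcopper species can equilibrate through an allenoate, places CH3 and H cis and therefore CH2OSi and CO2Me cis, which is the Z geometry of the side chain.

Step 4
Reactants: 5 methyl (2Z)-4-(tert-butyldimethylsilyloxy)-3-methylbut-2-enoate
Product: 6 (2Z)-4-(tert-butyldimethylsilyloxy)-3-methylbut-2-en-1-ol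
Conditions: i-Bu2AlH (2.2 equiv), CH2Cl2, −78 °C; aq. potassium sodium tartrate
Reagents that add atoms: none
Why: 1,2-Reduction of an α,β-unsaturated ester to the allylic alcohol by an aluminium hydride does not touch the alkene geometry, and the silyl ether prevents lactonisation of the Z-configured γ-oxygenated system.

Step 5
Reactants: 6 (2Z)-4-(tert-butyldimethylsilyloxy)-3-methylbut-2-en-1-ol
Product: 7 {[(2Z)-4-bromo-2-methylbut-2-en-1-yl]oxy}(tert-butyl)dimethylsilane
Conditions: CBr4, PPh3, CH2Cl2, 0 °C
Reagents that add atoms: tetrabromomethane, BrC(Br)(Br)Br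
Why: Appel bromination displaces the alkoxyphosphonium group by SN2 at the primary carbon, so neither allylic transposition nor Z/E isomerisation is expected at 0 °C, and the neutral conditions spare the silyl ether.

Step 6
Reactants: 7 {[(2Z)-4-bromo-2-methylbut-2-en-1-yl]oxy}(tert-butyl)dimethylsilane; 8 3,5-dimethoxyphenol
Product: 10 2-[(2Z)-4-(tert-butyldimethylsilyloxy)-3-methylbut-2-en-1-yl]-3,5-dimethoxyphenol, via sodium 3,5-dimethoxyphenoxide 9 (not isolated)
Conditions: NaH (1 equiv to 8), toluene, 0 °C → rt; then 7 (0.5 equiv), rt
Reagents that add atoms: none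
Why: Ortho C-alkylation of a phenoxide: in toluene the tight sodium phenoxide ion pair delivers the allylic bromide to an ortho carbon through a sodium-bridged SN2 transition state, which favours C2 (both ortho carbons are equivalent) over oxygen and over the para carbon. Attack at the primary carbon keeps the Z geometry, and the excess of phenoxide limits double alkylation.

Step 7
Reactants: 11 3,4-dihydroxybenzoic acid
Product: 12 3,4-bis(acetyloxy)benzoic acid
Conditions: Ac2O, pyridine, 0 °C → rt; aq. HCl work-up
Reagents that add atoms: acetic anhydride, CC(=O)OC(C)=O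
Why: O-Acetylation of the catechol; any mixed anhydride at the carboxyl group is hydrolysed in the work-up. The acetates make ring B electron-poor for steps 11 and 13.

Step 8
Reactants: 12 3,4-bis(acetyloxy)benzoic acid
Product: 14 5-{[3,4-bis(acetyloxy)phenyl](hydroxy)methylidene}-2,2-dimethyl-1,3-dioxane-4,6-dione, via 3,4-bis(acetyloxy)benzoyl chloride 13 (not isolated)
Conditions: (COCl)2, DMF (cat.), CH2Cl2, 0 °C → rt; then Meldrum's acid, pyridine, CH2Cl2, 0 °C → rt; cold dilute HCl wash
Reagents that add atoms: Meldrum's acid (2,2-dimethyl-1,3-dioxane-4,6-dione), CC1(C)OC(=O)CC(=O)O1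
Why: C-Acylation of Meldrum's acid by an aroyl chloride with pyridine as base is the standard entry to β-keto esters; aryl acetates are stable to pyridine at this temperature.

Step 9
Reactants: 14 5-{[3,4-bis(acetyloxy)phenyl](hydroxy)methylidene}-2,2-dimethyl-1,3-dioxane-4,6-dione
Product: 15 prop-2-en-1-yl 3-[3,4-bis(acetyloxy)phenyl]-3-oxopropanoate
Conditions: allyl alcohol (3 equiv), toluene, 90 °C
Reagents that add atoms: allyl alcohol (prop-2-en-1-ol), C=CCO
Why: Thermal fragmentation of the acyl Meldrum's acid to an acylketene with loss of acetone and CO2, and trapping by the alcohol (alcoholysis), should give the allyl β-keto ester under neutral conditions that leave the acetates intact.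

Step 10
Reactants: 15 prop-2-en-1-yl 3-[3,4-bis(acetyloxy)phenyl]-3-oxopropanoate
Product: 16 prop-2-en-1-yl (3R)-3-[3,4-bis(acetyloxy)phenyl]-3-hydroxypropanoate
Conditions: RuCl[(R,R)-TsDPEN](p-cymene) (1 mol %), HCO2H/Et3N (5:2), EtOAc, 30 °C
Reagents that add atoms: none
Why: Asymmetric transfer hydrogenation of an aryl ketone by a ruthenium hydride with a chiral diamine ligand (outer-sphere transfer of hydride and proton); the aryl group is held by a CH–π contact with the cymene ligand, so the (R,R)-catalyst should deliver hydride to the face that gives the R carbinol. No H2 is present, so the allyl ester is not reduced, and the acidic medium preserves the acetates.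

Step 11
Reactants: 10 2-[(2Z)-4-(tert-butyldimethylsilyloxy)-3-methylbut-2-en-1-yl]-3,5-dimethoxyphenol; 16 prop-2-en-1-yl (3R)-3-[3,4-bis(acetyloxy)phenyl]-3-hydroxypropanoate
Product: 17 prop-2-en-1-yl (3S)-3-[3,4-bis(acetyloxy)phenyl]-3-{2-[(2Z)-4-(tert-butyldimethylsilyloxy)-3-methylbut-2-en-1-yl]-3,5-dimethoxyphenoxy}propanoate
Conditions: PPh3, DIAD, toluene, 0 °C → rt
Reagents that add atoms: none
Why: Mitsunobu etherification: the phenol displaces the alkoxyphosphonium group of 16 by SN2 with inversion, so the R carbinol becomes the S aryl ether (priority order O > aryl > CH2 in both). The electron-poor diacetoxyphenyl ring disfavours a benzylic cation and so protects the configuration, and toluene at low temperature limits β-elimination to the cinnamate.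

Step 12
Reactants: 17 prop-2-en-1-yl (3S)-3-[3,4-bis(acetyloxy)phenyl]-3-{2-[(2Z)-4-(tert-butyldimethylsilyloxy)-3-methylbut-2-en-1-yl]-3,5-dimethoxyphenoxy}propanoate
Product: 18 (3S)-3-[3,4-bis(acetyloxy)phenyl]-3-{2-[(2Z)-4-(tert-butyldimethylsilyloxy)-3-methylbut-2-en-1-yl]-3,5-dimethoxyphenoxy}propanoic acid
Conditions: Pd(PPh3)4 (5 mol %), N-methylaniline (3 equiv), THF, rt; aq. KHSO4 wash
Reagents that add atoms: none
Why: Tsuji–Trost deallylation: zerovalent palladium ionises the allyl ester to a π-allyl complex that is trapped by the weakly nucleophilic amine. The medium is neutral, so neither E1cB loss of the β-aryloxy group nor cleavage of the acetates or the silyl ether is expected.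

Step 13
Reactants: 18 (3S)-3-[3,4-bis(acetyloxy)phenyl]-3-{2-[(2Z)-4-(tert-butyldimethylsilyloxy)-3-methylbut-2-en-1-yl]-3,5-dimethoxyphenoxy}propanoic acid
Product: 20 (2S)-2-[3,4-bis(acetyloxy)phenyl]-8-[(2Z)-4-(tert-butyldimethylsilyloxy)-3-methylbut-2-en-1-yl]-5,7-dimethoxy-2,3-dihydro-4H-chromen-4-one, via acid chloride 19 (not isolated)
Conditions: 1-chloro-N,N,2-trimethylprop-1-en-1-amine (1.2 equiv), CH2Cl2, 0 °C; then ZnCl2 (1 M in Et2O, 1.5 equiv), −20 → 0 °C
Reagents that add atoms: none
Why: The α-chloroenamine converts the acid into acid chloride 19 without releasing acid (its co-product is a neutral amide), and ZnCl2 then polarises the C–Cl bond to an acylium-type electrophile. C4a attacks this carbon to give an arenium ion stabilised by O1 and the 5-methoxy group (ortho) and by the 7-methoxy group (para), and loss of a proton restores ring A. This is an intramolecular Friedel–Crafts acylation, the established way from 3-aryloxypropanoic acids to chroman-4-ones. Ring C closes as a six-membered ring by electrophilic aromatic substitution, exo with respect to the acylium C=O and endo with respect to the C4a=C8a bond of the arene. No stereocentre is formed; C2 takes no part in the bond formation, so its S configuration should be carried over unchanged. Regiochemically only C4a is available, because the other ortho carbon C8 bears the side chain and C6 cannot be reached by the three-atom tether. Chemically, acylation must outrun heterolysis of the benzylic C2–O1 bond and β-elimination to a cinnamoyl chloride; the strongly activated ring A (reaction at or below 0 °C with a mild Lewis acid) and the electron-poor ring B are meant to secure this. The amide co-product buffers the HCl that is formed, which should protect the silyl ether and the alkene.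

Step 14
Reactants: 20 (2S)-2-[3,4-bis(acetyloxy)phenyl]-8-[(2Z)-4-(tert-butyldimethylsilyloxy)-3-methylbut-2-en-1-yl]-5,7-dimethoxy-2,3-dihydro-4H-chromen-4-one
Product: 21 (2S)-2-[3,4-bis(acetyloxy)phenyl]-8-[(2Z)-4-(tert-butyldimethylsilyloxy)-3-methylbut-2-en-1-yl]-5-hydroxy-7-methoxy-2,3-dihydro-4H-chromen-4-one
Conditions: MgI2·OEt2 (2.5 equiv), toluene/Et2O, 50 °C; aq. NH4Cl
Reagents that add atoms: none
Why: Chelation-assisted ether cleavage: magnesium binds between the C4 carbonyl and the peri 5-methoxy oxygen and iodide removes the methyl group by SN2 (demethylation of ortho-carbonyl aryl methyl ethers with magnesium iodide); the 7-methoxy group cannot chelate and should remain. The aprotic, weakly Lewis-acidic medium is expected to leave the acetates, the silyl ether and C2 untouched.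

Step 15
Reactants: 21 (2S)-2-[3,4-bis(acetyloxy)phenyl]-8-[(2Z)-4-(tert-butyldimethylsilyloxy)-3-methylbut-2-en-1-yl]-5-hydroxy-7-methoxy-2,3-dihydro-4H-chromen-4-one
Product: 22 (2S)-2-(3,4-dihydroxyphenyl)-5-hydroxy-8-[(2Z)-4-hydroxy-3-methylbut-2-en-1-yl]-7-methoxy-2,3-dihydro-4H-chromen-4-one
Conditions: HCl (1.25 M in MeOH), 0 °C → rt, under argon
Reagents that add atoms: none
Why: Acid-catalysed transesterification of the two aryl acetates and methanolysis of the primary silyl ether; no base is present, so ring C cannot open and C2 stays S, and dilute acid at or below room temperature should not ionise the primary allylic alcohol.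

## Compound list

1 | prop-2-yn-1-ol (propargyl alcohol) | C#CCO | starting material
2 | tert-butyldimethyl(prop-2-yn-1-yloxy)silane | C#CCO[Si](C)(C)C(C)(C)C | intermediate
3 | [3-(tert-butyldimethylsilyloxy)prop-1-yn-1-yl]lithium | [Li]C#CCO[Si](C)(C)C(C)(C)C | intermediate (not isolated)
4 | methyl 4-(tert-butyldimethylsilyloxy)but-2-ynoate | COC(=O)C#CCO[Si](C)(C)C(C)(C)C | intermediate
5 | methyl (2Z)-4-(tert-butyldimethylsilyloxy)-3-methylbut-2-enoate | COC(=O)/C=C(/C)CO[Si](C)(C)C(C)(C)C | intermediate
6 | (2Z)-4-(tert-butyldimethylsilyloxy)-3-methylbut-2-en-1-ol | OC/C=C(/C)CO[Si](C)(C)C(C)(C)C | intermediate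
7 | {[(2Z)-4-bromo-2-methylbut-2-en-1-yl]oxy}(tert-butyl)dimethylsilane | BrC/C=C(/C)CO[Si](C)(C)C(C)(C)C | intermediate
8 | 3,5-dimethoxyphenol | COc1cc(O)cc(OC)c1 | starting material
9 | sodium 3,5-dimethoxyphenoxide | [Na+].[O-]c1cc(OC)cc(OC)c1 | intermediate (not isolated)
10 | 2-[(2Z)-4-(tert-butyldimethylsilyloxy)-3-methylbut-2-en-1-yl]-3,5-dimethoxyphenol | COc1cc(OC)c(C/C=C(/C)CO[Si](C)(C)C(C)(C)C)c(O)c1 | intermediate
11 | 3,4-dihydroxybenzoic acid | OC(=O)c1ccc(O)c(O)c1 | starting material
12 | 3,4-bis(acetyloxy)benzoic acid | CC(=O)Oc1ccc(C(=O)O)cc1OC(C)=O | intermediate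
13 | 3,4-bis(acetyloxy)benzoyl chloride | CC(=O)Oc1ccc(C(Cl)=O)cc1OC(C)=O | intermediate (not isolated)
14 | 5-{[3,4-bis(acetyloxy)phenyl](hydroxy)methylidene}-2,2-dimethyl-1,3-dioxane-4,6-dione | CC(=O)Oc1ccc(C(O)=C2C(=O)OC(C)(C)OC2=O)cc1OC(C)=O | intermediate
15 | prop-2-en-1-yl 3-[3,4-bis(acetyloxy)phenyl]-3-oxopropanoate | C=CCOC(=O)CC(=O)c1ccc(OC(C)=O)c(OC(C)=O)c1 | intermediate
16 | prop-2-en-1-yl (3R)-3-[3,4-bis(acetyloxy)phenyl]-3-hydroxypropanoate | C=CCOC(=O)C[C@@H](O)c1ccc(OC(C)=O)c(OC(C)=O)c1 | intermediate
17 | prop-2-en-1-yl (3S)-3-[3,4-bis(acetyloxy)phenyl]-3-{2-[(2Z)-4-(tert-butyldimethylsilyloxy)-3-methylbut-2-en-1-yl]-3,5-dimethoxyphenoxy}propanoate | C=CCOC(=O)C[C@H](Oc1cc(OC)cc(OC)c1C/C=C(/C)CO[Si](C)(C)C(C)(C)C)c1ccc(OC(C)=O)c(OC(C)=O)c1 | intermediate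
18 | (3S)-3-[3,4-bis(acetyloxy)phenyl]-3-{2-[(2Z)-4-(tert-butyldimethylsilyloxy)-3-methylbut-2-en-1-yl]-3,5-dimethoxyphenoxy}propanoic acid | OC(=O)C[C@H](Oc1cc(OC)cc(OC)c1C/C=C(/C)CO[Si](C)(C)C(C)(C)C)c1ccc(OC(C)=O)c(OC(C)=O)c1 | intermediate (precursor of the key step)
19 | (3S)-3-[3,4-bis(acetyloxy)phenyl]-3-{2-[(2Z)-4-(tert-butyldimethylsilyloxy)-3-methylbut-2-en-1-yl]-3,5-dimethoxyphenoxy}propanoyl chloride | ClC(=O)C[C@H](Oc1cc(OC)cc(OC)c1C/C=C(/C)CO[Si](C)(C)C(C)(C)C)c1ccc(OC(C)=O)c(OC(C)=O)c1 | intermediate (not isolated)
20 | (2S)-2-[3,4-bis(acetyloxy)phenyl]-8-[(2Z)-4-(tert-butyldimethylsilyloxy)-3-methylbut-2-en-1-yl]-5,7-dimethoxy-2,3-dihydro-4H-chromen-4-one | COc1cc(OC)c2c(c1C/C=C(/C)CO[Si](C)(C)C(C)(C)C)O[C@H](c1ccc(OC(C)=O)c(OC(C)=O)c1)CC2=O | intermediate (product of the key step)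
21 | (2S)-2-[3,4-bis(acetyloxy)phenyl]-8-[(2Z)-4-(tert-butyldimethylsilyloxy)-3-methylbut-2-en-1-yl]-5-hydroxy-7-methoxy-2,3-dihydro-4H-chromen-4-one | COc1cc(O)c2c(c1C/C=C(/C)CO[Si](C)(C)C(C)(C)C)O[C@H](c1ccc(OC(C)=O)c(OC(C)=O)c1)CC2=O | intermediate
22 | (2S)-2-(3,4-dihydroxyphenyl)-5-hydroxy-8-[(2Z)-4-hydroxy-3-methylbut-2-en-1-yl]-7-methoxy-2,3-dihydro-4H-chromen-4-one | COc1cc(O)c2c(c1C/C=C(/C)CO)O[C@H](c1ccc(O)c(O)c1)CC2=O | target

## Step count and least certain steps

Total: 15 steps. Longest linear sequence: 11 steps (steps 1 to 6, then 11 to 15); the ring B branch (steps 7 to 10) joins at step 11.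

Step 13 (key step). The most likely failure is heterolysis of the benzylic C2–O1 bond, or β-elimination of the aryloxide from the activated acyl group, before ring closure; the acid chloride carries a leaving group in the β-position, and the HCl formed can also strip the silyl ether. The fallback sets out from 10 and returns at 20; it closes ring C before the stereocentre exists.
- 10 as its sodium salt would open β-propiolactone at the alkyl–oxygen bond to give the 3-aryloxypropanoic acid F1.
- Its acid chloride F2 (made as in step 13, not isolated), which has no benzylic leaving group, would be cyclised with ZnCl2 to the chroman-4-one F3.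
- Dehydrogenation with 2-iodoxybenzoic acid and 4-methoxypyridine N-oxide in DMSO at room temperature would give the chromone F4.
- Enantioselective conjugate addition of the arylboronic acid F5 would give 20. Conditions: Pd(OCOCF3)2, the enantiomer of the tert-butyl pyridine–oxazoline ligand that leads to the 2S product, NH4PF6, water, 1,2-dichloroethane, 60 °C.

Step 6. O-Alkylation, para alkylation at C4 and double alkylation can compete with the wanted ortho attack, because the phenoxide is an ambident nucleophile and the site depends on ion pairing. The fallback sets out from 8 and returns at 10; it replaces the ambident phenoxide by directed ortho-metalation.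
- 8 would be converted into the aryl diethylcarbamate F6 (ClCONEt2, K2CO3, MeCN).
- Lithiation with s-BuLi/TMEDA in THF at −78 °C should occur at the carbon between the carbamate and a methoxy group. Alkylation with 7 at −78 °C (after transmetalation with CuBr·SMe2 if needed) would give the alkylated carbamate F7.
- LiAlH4 in THF at 0 °C would release 10.

Step 11. β-Elimination of the activated carbinol to the cinnamate (acidic α-hydrogens) and partial loss of configuration through an ion pair can compete with SN2 attack by the hindered, ortho-substituted phenol; acetyl transfer from ring B to the phenoxide is a further risk. The fallback sets out from 10 and returns at 18, bypassing 16, 17 and step 12; it sets C2 by catalyst control and has no acidic α-hydrogens.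
- Iridium-catalysed enantioselective allylic etherification of the sodium salt of 10 with the cinnamyl methyl carbonate F8 (a ring B building block to be made separately) should give the branched allyl aryl ether F9. Conditions: [Ir(cod)Cl]2, chiral phosphoramidite ligand of the sense that gives the S ether, THF, rt → 50 °C.
- Hydroboration of the terminal alkene with 9-BBN and oxidation with NaBO3·4H2O would give the primary alcohol F10.
- TEMPO/PhI(OAc)2 in MeCN–water would oxidise F10 to 18.

Step 14. Iodide may substitute at the allylic carbon of the side chain after magnesium coordinates the silyl ether, the Lewis acid may open ring C with loss of configuration at C2, and the 7-methoxy group may be cleaved slowly on prolonged heating. The fallback sets out from 7 and 16 and returns at 21; it differentiates O5 from the start so that no dealkylation is needed.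
- Monosilylation of commercial 5-methoxyresorcinol (i-Pr3SiCl, imidazole, DMF) would give the silyloxyphenol F11.
- C-Alkylation with 7 as in step 6 is expected between OH and OMe, because the bulky silyloxy group shields its own neighbours; it would give the alkylated phenol F12.
- Mitsunobu coupling with 16 as in step 11 would give the allyl ester F13, and deallylation as in step 12 the acid F14.
- Ring closure as in step 13 through the acid chloride F15 (not isolated) would give the 5-silyloxy-7-methoxyflavanone F16.
- KHF2 in MeOH at room temperature, which cleaves aryl silyl ethers in preference to alkyl silyl ethers, would then give 21.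

## Further compounds

F1 | step 13 | 3-{2-[(2Z)-4-(tert-butyldimethylsilyloxy)-3-methylbut-2-en-1-yl]-3,5-dimethoxyphenoxy}propanoic acid | OC(=O)CCOc1cc(OC)cc(OC)c1C/C=C(/C)CO[Si](C)(C)C(C)(C)C
F2 | step 13 | 3-{2-[(2Z)-4-(tert-butyldimethylsilyloxy)-3-methylbut-2-en-1-yl]-3,5-dimethoxyphenoxy}propanoyl chloride | ClC(=O)CCOc1cc(OC)cc(OC)c1C/C=C(/C)CO[Si](C)(C)C(C)(C)C
F3 | step 13 | 8-[(2Z)-4-(tert-butyldimethylsilyloxy)-3-methylbut-2-en-1-yl]-5,7-dimethoxy-2,3-dihydro-4H-chromen-4-one | COc1cc(OC)c2c(c1C/C=C(/C)CO[Si](C)(C)C(C)(C)C)OCCC2=O
F4 | step 13 | 8-[(2Z)-4-(tert-butyldimethylsilyloxy)-3-methylbut-2-en-1-yl]-5,7-dimethoxy-4H-chromen-4-one | COc1cc(OC)c2c(c1C/C=C(/C)CO[Si](C)(C)C(C)(C)C)OC=CC2=O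
F5 | step 13 | [3,4-bis(acetyloxy)phenyl]boronic acid | CC(=O)Oc1ccc(B(O)O)cc1OC(C)=O
F6 | step 6 | 3,5-dimethoxyphenyl N,N-diethylcarbamate | CCN(CC)C(=O)Oc1cc(OC)cc(OC)c1
F7 | step 6 | 2-[(2Z)-4-(tert-butyldimethylsilyloxy)-3-methylbut-2-en-1-yl]-3,5-dimethoxyphenyl N,N-diethylcarbamate | CCN(CC)C(=O)Oc1cc(OC)cc(OC)c1C/C=C(/C)CO[Si](C)(C)C(C)(C)C
F8 | step 11 | (2E)-3-[3,4-bis(acetyloxy)phenyl]prop-2-en-1-yl methyl carbonate | COC(=O)OC/C=C/c1ccc(OC(C)=O)c(OC(C)=O)c1
F9 | step 11 | 4-[(1S)-1-{2-[(2Z)-4-(tert-butyldimethylsilyloxy)-3-methylbut-2-en-1-yl]-3,5-dimethoxyphenoxy}prop-2-en-1-yl]-1,2-phenylene diacetate | C=C[C@H](Oc1cc(OC)cc(OC)c1C/C=C(/C)CO[Si](C)(C)C(C)(C)C)c1ccc(OC(C)=O)c(OC(C)=O)c1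
F10 | step 11 | 4-[(1S)-1-{2-[(2Z)-4-(tert-butyldimethylsilyloxy)-3-methylbut-2-en-1-yl]-3,5-dimethoxyphenoxy}-3-hydroxypropyl]-1,2-phenylene diacetate | OCC[C@H](Oc1cc(OC)cc(OC)c1C/C=C(/C)CO[Si](C)(C)C(C)(C)C)c1ccc(OC(C)=O)c(OC(C)=O)c1
F11 | step 14 | 3-methoxy-5-[(triisopropylsilyl)oxy]phenol | COc1cc(O)cc(O[Si](C(C)C)(C(C)C)C(C)C)c1
F12 | step 14 | 2-[(2Z)-4-(tert-butyldimethylsilyloxy)-3-methylbut-2-en-1-yl]-3-methoxy-5-[(triisopropylsilyl)oxy]phenol | COc1cc(O[Si](C(C)C)(C(C)C)C(C)C)cc(O)c1C/C=C(/C)CO[Si](C)(C)C(C)(C)C
F13 | step 14 | prop-2-en-1-yl (3S)-3-[3,4-bis(acetyloxy)phenyl]-3-{2-[(2Z)-4-(tert-butyldimethylsilyloxy)-3-methylbut-2-en-1-yl]-3-methoxy-5-[(triisopropylsilyl)oxy]phenoxy}propanoate | C=CCOC(=O)C[C@H](Oc1cc(O[Si](C(C)C)(C(C)C)C(C)C)cc(OC)c1C/C=C(/C)CO[Si](C)(C)C(C)(C)C)c1ccc(OC(C)=O)c(OC(C)=O)c1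
F14 | step 14 | (3S)-3-[3,4-bis(acetyloxy)phenyl]-3-{2-[(2Z)-4-(tert-butyldimethylsilyloxy)-3-methylbut-2-en-1-yl]-3-methoxy-5-[(triisopropylsilyl)oxy]phenoxy}propanoic acid | OC(=O)C[C@H](Oc1cc(O[Si](C(C)C)(C(C)C)C(C)C)cc(OC)c1C/C=C(/C)CO[Si](C)(C)C(C)(C)C)c1ccc(OC(C)=O)c(OC(C)=O)c1
F15 | step 14 | (3S)-3-[3,4-bis(acetyloxy)phenyl]-3-{2-[(2Z)-4-(tert-butyldimethylsilyloxy)-3-methylbut-2-en-1-yl]-3-methoxy-5-[(triisopropylsilyl)oxy]phenoxy}propanoyl chloride | ClC(=O)C[C@H](Oc1cc(O[Si](C(C)C)(C(C)C)C(C)C)cc(OC)c1C/C=C(/C)CO[Si](C)(C)C(C)(C)C)c1ccc(OC(C)=O)c(OC(C)=O)c1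
F16 | step 14 | (2S)-2-[3,4-bis(acetyloxy)phenyl]-8-[(2Z)-4-(tert-butyldimethylsilyloxy)-3-methylbut-2-en-1-yl]-7-methoxy-5-[(triisopropylsilyl)oxy]-2,3-dihydro-4H-chromen-4-one | COc1cc(O[Si](C(C)C)(C(C)C)C(C)C)c2c(c1C/C=C(/C)CO[Si](C)(C)C(C)(C)C)O[C@H](c1ccc(OC(C)=O)c(OC(C)=O)c1)CC2=O
A1 | alternative 1 | 6,8-dimethoxy-3-methyl-1-benzoxepin-2(5H)-one | COc1cc(OC)c2C/C=C(C)\C(=O)Oc2c1
A2 | alternative 1 | 2-allyl-3,5-dimethoxyphenyl 2-methylprop-2-enoate | C=CCc1c(OC)cc(OC)cc1OC(=O)C(C)=C
A3 | alternative 1 | 2-[(2Z)-4-hydroxy-3-methylbut-2-en-1-yl]-3,5-dimethoxyphenol | COc1cc(OC)c(C/C=C(/C)CO)c(O)c1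
A4 | alternative 2 | (2S)-2-[3,4-bis(methoxymethoxy)phenyl]-5-bromo-2,3-dihydro-4H-pyran-4-one | BrC1=CO[C@H](c2ccc(OCOC)c(OCOC)c2)CC1=O
A5 | alternative 2 | (3Z,6Z)-8-(tert-butyldimethylsilyloxy)-1,3-dimethoxy-7-methyl-1-(trimethylsilyloxy)octa-1,3,6-triene (ketene acetal geometry left open) | COC(O[Si](C)(C)C)=C/C(OC)=C/C/C=C(/C)CO[Si](C)(C)C(C)(C)C
A6 | alternative 2 | (2S)-2-[3,4-bis(methoxymethoxy)phenyl]-8-[(2Z)-4-(tert-butyldimethylsilyloxy)-3-methylbut-2-en-1-yl]-5-hydroxy-7-methoxy-2,3-dihydro-4H-chromen-4-one | COc1cc(O)c2c(c1C/C=C(/C)CO[Si](C)(C)C(C)(C)C)O[C@H](c1ccc(OCOC)c(OCOC)c1)CC2=O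
A7 | alternative 3 | 1-{2-{[3,4-bis(tert-butyldimethylsilyloxy)phenyl]methoxy}-6-(tert-butyldimethylsilyloxy)-3-[(2Z)-4-(tert-butyldimethylsilyloxy)-3-methylbut-2-en-1-yl]-4-methoxyphenyl}-2-diazoethan-1-one | COc1cc(O[Si](C)(C)C(C)(C)C)c(C(=O)C=[N+]=[N-])c(OCc2ccc(O[Si](C)(C)C(C)(C)C)c(O[Si](C)(C)C(C)(C)C)c2)c1C/C=C(/C)CO[Si](C)(C)C(C)(C)C
A8 | alternative 3 | (2S)-2-[3,4-bis(tert-butyldimethylsilyloxy)phenyl]-5-(tert-butyldimethylsilyloxy)-8-[(2Z)-4-(tert-butyldimethylsilyloxy)-3-methylbut-2-en-1-yl]-7-methoxy-2,3-dihydro-4H-chromen-4-one | COc1cc(O[Si](C)(C)C(C)(C)C)c2c(c1C/C=C(/C)CO[Si](C)(C)C(C)(C)C)O[C@H](c1ccc(O[Si](C)(C)C(C)(C)C)c(O[Si](C)(C)C(C)(C)C)c1)CC2=O
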